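**Plan**

- Retrosynthesis: remove the C2 acetate; cut the side chain at C6' (methyl addition to a methyl ketone), at C3'=C4' (Wittig) and at C2'–CH3 (methylcuprate addition to a C8 ynoate); open the oxirane C3–C4 bond together with C4–O (retro-Darzens) to a C3 bromomethyl ketone and a C4 methyl ketone on a cyclopentane; then cut C7–C6 (conjugate addition), C8–CHO (carbonylation) and C1–C2 (asymmetric conjugate addition) back to 3-methylcyclopent-2-en-1-one.
- Enabling feature: in the seven-membered ring the oxirane CH (C3) sits between the acetoxy carbon C2 and the methyl-bearing oxirane carbon C4. With C2 as a ketone, C3 is its only enolisable position (C1 is quaternary) and C4 is a methyl ketone carbonyl, so the 2-oxo-3,4-epoxide is a Darzens retron that closes the carbocycle and the oxirane together.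
- Forward order: the cyclopentane is substituted first (C1, then C7, then C8), the (Z)-enoate handle is installed, the seven-membered ring and oxirane close in one step, C2 is reduced, then the dienol chain and the acetate follow.
- Stereochemistry: C1 from a ligand-controlled copper-catalysed conjugate addition; C7 by addition anti to the silylvinyl group; C8 by equilibration to trans; C3/C4 from the antiperiplanar Darzens closure on the face opposite the C1 methyl; C2 by hydride addition anti to the oxirane; the Z-alkene from syn-carbocupration and the E-alkene from a stabilised ylide.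

Key step: step 10

Remark: atoms are numbered on the bicyclo[5.3.0]decane core of the target (C1 quaternary ring-fusion carbon with CH3, C2 acetoxy carbon, C3 and C4 oxirane carbons with CH3 on C4, C5, C6, C7 ring-fusion CH, C8 side-chain carbon, C9, C10; side chain C1'–C7' as a hepta-2,4-dien-2-yl group). The same labels are used for the corresponding atoms of all intermediates. It is assumed that both enantiomers of the sulfonate-bearing NHC ligand precursor are accessible; the one giving the (S)-quaternary centre is used.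

**Step 1**
Reactants: 1 3-methylcyclopent-2-en-1-one; 2 ethynyltrimethylsilane
Product: 5 (S)-3-methyl-3-[1-(trimethylsilyl)ethenyl]cyclopent-1-en-1-yl trifluoromethanesulfonate, via vinylalane 3 (not isolated), via aluminium enolate 4 (not isolated)
Conditions: 2, i-Bu2AlH, hexanes, 55 °C; then 1, Cu(OTf)2 (5 mol %), chiral sulfonate-bearing imidazolinium salt (NHC precursor, 6 mol %), THF, −30 °C; then MeLi, PhNTf2, −78 → 0 °C
Reagents that add atoms: N-phenylbis(trifluoromethanesulfonimide), O=S(=O)(N(c1ccccc1)S(=O)(=O)C(F)(F)F)C(F)(F)F; diisobutylaluminium hydride, CC(C)C[AlH]CC(C)C (its aluminium and isobutyl groups stay only in 3 and 4)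
Why: α-Selective hydroalumination of 2 gives vinylalane 3, whose NHC–copper-catalysed asymmetric conjugate addition to the β-methyl enone (a precedented way to silylvinyl-bearing quaternary centres) should set C1 as (S) under ligand control, and O-triflation of the regiodefined enolate 4 after activation as its lithium ate complex fixes the enol triflate on the C7 side.

**Step 2**
Reactants: 5 (S)-3-methyl-3-[1-(trimethylsilyl)ethenyl]cyclopent-1-en-1-yl trifluoromethanesulfonate
Product: 6 (S)-3-methyl-3-[1-(trimethylsilyl)ethenyl]cyclopent-1-ene-1-carbaldehyde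
Conditions: Pd(PPh3)4 (5 mol %), LiCl, CO (1 atm), Bu3SnH (slow addition), THF, 50 °C
Reagents that add atoms: carbon monoxide, [C-]#[O+]
Why: Palladium-catalysed reductive carbonylation (Stille-type formylation) of the vinyl triflate by oxidative addition, CO insertion and hydride transfer from the stannane should give the enal without touching the vinylsilane, and no stereocentre is formed.

**Step 3**
Reactants: 6 (S)-3-methyl-3-[1-(trimethylsilyl)ethenyl]cyclopent-1-ene-1-carbaldehyde; 7 2-(2-bromoethyl)-2-methyl-1,3-dioxolane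
Product: 10 (1R,2S,3S)-3-methyl-2-[2-(2-methyl-1,3-dioxolan-2-yl)ethyl]-3-[1-(trimethylsilyl)ethenyl]cyclopentane-1-carbaldehyde, via Grignard reagent 8 (not isolated), via silyl enol ether 9 (not isolated)
Conditions: 7, Mg, THF, rt; then CuBr·SMe2 (10 mol %), Me3SiCl, 6, THF, −78 °C; then K2CO3, MeOH, rt
Reagents that add atoms: magnesium, [Mg], and chlorotrimethylsilane, C[Si](C)(C)Cl (both leave atoms only in the intermediates 8 and 9, not in 10)
Why: Copper-catalysed, silyl-chloride-accelerated conjugate addition of Grignard reagent 8 to the enal (Nakamura–Kuwajima conditions) should occur at C7 anti to the bulky silylvinyl group on the neighbouring quaternary C1, and base-mediated methanolysis of 9 with equilibration places the C8 formyl group trans to the new C7 chain under thermodynamic control.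

**Step 4**
Reactants: 10 (1R,2S,3S)-3-methyl-2-[2-(2-methyl-1,3-dioxolan-2-yl)ethyl]-3-[1-(trimethylsilyl)ethenyl]cyclopentane-1-carbaldehyde
Product: 11 (1S,2S,3R)-3-ethynyl-1-methyl-2-[2-(2-methyl-1,3-dioxolan-2-yl)ethyl]-1-[1-(trimethylsilyl)ethenyl]cyclopentane
Conditions: dimethyl (1-diazo-2-oxopropyl)phosphonate, K2CO3, MeOH, 0 °C → rt
Reagents that add atoms: dimethyl (1-diazo-2-oxopropyl)phosphonate, COP(=O)(OC)C(=[N+]=[N-])C(C)=O
Why: Seyferth–Gilbert homologation with the Ohira–Bestmann reagent should convert the aldehyde into the terminal alkyne through an alkylidene carbene 1,2-hydrogen shift, the basic medium keeping the epimerisable C8 centre in its trans configuration.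

**Step 5**
Reactants: 11 (1S,2S,3R)-3-ethynyl-1-methyl-2-[2-(2-methyl-1,3-dioxolan-2-yl)ethyl]-1-[1-(trimethylsilyl)ethenyl]cyclopentane
Product: 12 methyl 3-{(1R,2S,3S)-3-methyl-2-[2-(2-methyl-1,3-dioxolan-2-yl)ethyl]-3-[1-(trimethylsilyl)ethenyl]cyclopentyl}prop-2-ynoate
Conditions: LDA, THF, −78 °C; then ClCO2Me, −78 → 0 °C
Reagents that add atoms: methyl chloroformate, COC(=O)Cl
Why: Acylation of the lithium acetylide with a chloroformate is a standard ynoate synthesis, and the non-nucleophilic amide base leaves ketal and vinylsilane untouched.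

**Step 6**
Reactants: 12 methyl 3-{(1R,2S,3S)-3-methyl-2-[2-(2-methyl-1,3-dioxolan-2-yl)ethyl]-3-[1-(trimethylsilyl)ethenyl]cyclopentyl}prop-2-ynoate
Product: 13 methyl (2Z)-3-{(1R,2S,3S)-3-methyl-2-[2-(2-methyl-1,3-dioxolan-2-yl)ethyl]-3-[1-(trimethylsilyl)ethenyl]cyclopentyl}but-2-enoate
Conditions: Me2CuLi (from MeLi, CuI), THF, −78 °C; MeOH quench at −78 °C
Reagents that add atoms: lithium dimethylcuprate, [Li+].C[Cu-]C
Why: syn-Carbocupration of the ynoate (conjugate addition of a lithium dialkylcuprate to an acetylenic ester) with protonation of the vinylcopper at −78 °C should place CH3 and H cis, hence ring and ester cis, which is the (Z)-trisubstituted alkene of the target.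

**Step 7**
Reactants: 13 methyl (2Z)-3-{(1R,2S,3S)-3-methyl-2-[2-(2-methyl-1,3-dioxolan-2-yl)ethyl]-3-[1-(trimethylsilyl)ethenyl]cyclopentyl}but-2-enoate
Product: 15 methyl (2Z)-3-{(1R,2S,3S)-3-(1-bromoethenyl)-3-methyl-2-[2-(2-methyl-1,3-dioxolan-2-yl)ethyl]cyclopentyl}but-2-enoate, via dibromide 14 (not isolated)
Conditions: Br2 (1.0 equiv), CH2Cl2, −78 °C, dark; then NaOMe, MeOH, 0 °C
Reagents that add atoms: bromine, BrBr
Why: Bromodesilylation by anti addition of bromine to the electron-rich vinylsilane (the electron-poor enoate should not react at −78 °C) and methoxide-induced anti elimination of the silyl group and bromide from 14 should give the 1-bromoethenyl group.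

**Step 8**
Reactants: 15 methyl (2Z)-3-{(1R,2S,3S)-3-(1-bromoethenyl)-3-methyl-2-[2-(2-methyl-1,3-dioxolan-2-yl)ethyl]cyclopentyl}but-2-enoate
Product: 16 methyl (2Z)-3-{(1R,2S,3S)-3-(bromoacetyl)-3-methyl-2-[2-(2-methyl-1,3-dioxolan-2-yl)ethyl]cyclopentyl}but-2-enoate
Conditions: NBS, cat. HBr, MeCN/H2O (4:1), 0 °C → rt, dark; then aq. Na2S2O3
Reagents that add atoms: N-bromosuccinimide, O=C1CCC(=O)N1Br; water, O
Why: Oxidative hydrolysis of a vinyl bromide, in which electrophilic bromine adds to the terminal CH2, water captures the bromine-stabilised cation and the geminal bromohydrin loses HBr, should give the bromomethyl ketone with the halogen placed regiospecifically on C3.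

**Step 9**
Reactants: 16 methyl (2Z)-3-{(1R,2S,3S)-3-(bromoacetyl)-3-methyl-2-[2-(2-methyl-1,3-dioxolan-2-yl)ethyl]cyclopentyl}but-2-enoate
Product: 17 methyl (2Z)-3-[(1R,2S,3S)-3-(bromoacetyl)-3-methyl-2-(3-oxobutyl)cyclopentyl]but-2-enoate
Conditions: PPTS, acetone/H2O, 50 °C
Reagents that add atoms: water, O
Why: Mild acid-catalysed ketal hydrolysis should liberate the C4 methyl ketone while the α-bromo ketone and the enoate are stable to these conditions.

**Step 10**
Reactants: 17 methyl (2Z)-3-[(1R,2S,3S)-3-(bromoacetyl)-3-methyl-2-(3-oxobutyl)cyclopentyl]but-2-enoate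
Product: 18 methyl (2Z)-3-[(1S,3R,4R,7S,8R)-3,4-epoxy-1,4-dimethyl-2-oxobicyclo[5.3.0]decan-8-yl]but-2-enoate
Conditions: KOt-Bu (1.05 equiv), t-BuOH/THF (1:4), 0.005 M, −20 → 0 °C
Reagents that add atoms: none
Why: Proposed new method: the bromomethyl ketone, by far the strongest carbon acid present and enolisable only toward C3 because C1 is quaternary, is deprotonated, the bromo-enolate adds reversibly through C3 to the C4 methyl ketone, and the bromohydrin alkoxide then displaces bromide, so that the C3–C4 bond and the oxirane form in one operation; the closest known reaction type is the Darzens condensation of α-halo ketones with ketones and its intramolecular variants that close five- and six-membered rings. The carbocycle closes in a 7-(enolendo)-exo-trig aldol step and the oxirane in a 3-exo-tet displacement. Both new stereocentres (C3 and C4) are fixed by the displacement, which needs the C4–O and C3–Br bonds antiperiplanar and can therefore give only the cis-fused oxirane, while aldolates that cannot reach this geometry return by retro-aldol. In the chair-like transition state of the trans-fused bicycle the C1 methyl group is pseudo-axial on the lower face, so the axial C4 alkoxide should sit on the upper face and the oxirane is expected anti to the angular methyl, as the target requires. The step needs enolisation at C3 in preference to the methyl ketone (secured by the large acidity gap under equilibrating alkoxide conditions), the seven-membered aldol in preference to the five-membered aldol of the C5 enolate onto C2 (which would give a strained trans-bicyclo[3.3.0]octane), and high dilution against intermolecular alkylation.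

**Step 11**
Reactants: 18 methyl (2Z)-3-[(1S,3R,4R,7S,8R)-3,4-epoxy-1,4-dimethyl-2-oxobicyclo[5.3.0]decan-8-yl]but-2-enoate
Product: 19 methyl (2Z)-3-[(1S,2S,3S,4R,7S,8R)-3,4-epoxy-2-hydroxy-1,4-dimethylbicyclo[5.3.0]decan-8-yl]but-2-enoate
Conditions: NaBH4, CeCl3·7H2O, MeOH, −78 °C
Reagents that add atoms: none
Why: In this Luche reduction of an α,β-epoxy ketone the hydride is expected to add anti to the oxirane C–O bond (Felkin–Anh and cerium-chelate models), which should give the cis-epoxy alcohol with the (2S) configuration and leave the conjugated ester untouched.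

**Step 12**
Reactants: 19 methyl (2Z)-3-[(1S,2S,3S,4R,7S,8R)-3,4-epoxy-2-hydroxy-1,4-dimethylbicyclo[5.3.0]decan-8-yl]but-2-enoate
Product: 20 (2Z)-3-[(1S,2S,3S,4R,7S,8R)-3,4-epoxy-2-hydroxy-1,4-dimethylbicyclo[5.3.0]decan-8-yl]but-2-en-1-ol
Conditions: i-Bu2AlH (3.5 equiv), CH2Cl2, −78 °C; aq. potassium sodium tartrate
Reagents that add atoms: none
Why: Reduction of the enoate to the allylic alcohol with the aluminium hydride at low temperature is standard, and the hindered trisubstituted oxirane and the (Z)-alkene should survive at −78 °C.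

**Step 13**
Reactants: 20 (2Z)-3-[(1S,2S,3S,4R,7S,8R)-3,4-epoxy-2-hydroxy-1,4-dimethylbicyclo[5.3.0]decan-8-yl]but-2-en-1-ol
Product: 22 (3E,5Z)-6-[(1S,2S,3S,4R,7S,8R)-3,4-epoxy-2-hydroxy-1,4-dimethylbicyclo[5.3.0]decan-8-yl]hepta-3,5-dien-2-one, via Z-enal 21 (not isolated)
Conditions: MnO2 (20 equiv), Ph3P=CHC(O)CH3, CH2Cl2, rt → 40 °C
Reagents that add atoms: 1-(triphenyl-λ5-phosphanylidene)propan-2-one, CC(=O)C=P(c1ccccc1)(c1ccccc1)c1ccccc1
Why: In this tandem oxidation–Wittig olefination MnO2 should oxidise only the allylic alcohol, and the stabilised ylide traps enal 21 as it forms (limiting Z to E isomerisation) to give the new double bond with (E) geometry.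

**Step 14**
Reactants: 22 (3E,5Z)-6-[(1S,2S,3S,4R,7S,8R)-3,4-epoxy-2-hydroxy-1,4-dimethylbicyclo[5.3.0]decan-8-yl]hepta-3,5-dien-2-one
Product: 23 (1S,2S,3S,4R,7S,8R)-3,4-epoxy-8-[(2Z,4E)-6-hydroxy-6-methylhepta-2,4-dien-2-yl]-1,4-dimethylbicyclo[5.3.0]decan-2-ol
Conditions: MeLi, CeCl3 (anhydrous), THF, −78 °C; aq. NH4Cl
Reagents that add atoms: methyllithium, [Li]C
Why: Organocerium 1,2-addition to the methyl ketone of the dienone should give the tertiary dienyl carbinol without conjugate addition or oxirane opening, the free C2 hydroxyl being carried as its alkoxide.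

**Step 15**
Reactants: 23 (1S,2S,3S,4R,7S,8R)-3,4-epoxy-8-[(2Z,4E)-6-hydroxy-6-methylhepta-2,4-dien-2-yl]-1,4-dimethylbicyclo[5.3.0]decan-2-ol
Product: 24 (1S,2S,3S,4R,7S,8R)-3,4-epoxy-8-[(2Z,4E)-6-hydroxy-6-methylhepta-2,4-dien-2-yl]-1,4-dimethylbicyclo[5.3.0]decan-2-yl acetate
Conditions: Ac2O, pyridine, DMAP (cat.), CH2Cl2, 0 °C → rt
Reagents that add atoms: acetic anhydride, CC(=O)OC(C)=O
Why: Base-mediated acylation should acetylate the secondary C2 hydroxyl selectively, since the tertiary allylic hydroxyl is not esterified under these mild, non-acidic conditions.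

**Compound list**

1 | 3-methylcyclopent-2-en-1-one | CC1=CC(=O)CC1 | starting material
2 | ethynyltrimethylsilane | C#C[Si](C)(C)C | starting material
3 | diisobutyl[1-(trimethylsilyl)ethenyl]aluminium (vinylalane) | C=C([Si](C)(C)C)[Al](CC(C)C)CC(C)C | intermediate
4 | diisobutylaluminium (S)-3-methyl-3-[1-(trimethylsilyl)ethenyl]cyclopent-1-en-1-olate (aluminium enolate) | CC(C)C[Al](CC(C)C)OC1=C[C@@](C)(C(=C)[Si](C)(C)C)CC1 | intermediate
5 | (S)-3-methyl-3-[1-(trimethylsilyl)ethenyl]cyclopent-1-en-1-yl trifluoromethanesulfonate | O=S(=O)(OC1=C[C@@](C)(C(=C)[Si](C)(C)C)CC1)C(F)(F)F | intermediate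
6 | (S)-3-methyl-3-[1-(trimethylsilyl)ethenyl]cyclopent-1-ene-1-carbaldehyde | O=CC1=C[C@@](C)(C(=C)[Si](C)(C)C)CC1 | intermediate
7 | 2-(2-bromoethyl)-2-methyl-1,3-dioxolane | CC1(CCBr)OCCO1 | starting material
8 | [2-(2-methyl-1,3-dioxolan-2-yl)ethyl]magnesium bromide (Grignard reagent) | CC1(CC[Mg]Br)OCCO1 | intermediate
9 | trimethyl({(2S,3S)-3-methyl-2-[2-(2-methyl-1,3-dioxolan-2-yl)ethyl]-3-[1-(trimethylsilyl)ethenyl]cyclopentylidene}methoxy)silane (silyl enol ether of 10; enol ether geometry not defined) | CC1(OCCO1)CC[C@H]2C(=CO[Si](C)(C)C)CC[C@]2(C)C(=C)[Si](C)(C)C | intermediate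
10 | (1R,2S,3S)-3-methyl-2-[2-(2-methyl-1,3-dioxolan-2-yl)ethyl]-3-[1-(trimethylsilyl)ethenyl]cyclopentane-1-carbaldehyde | CC1(OCCO1)CC[C@H]2[C@H](C=O)CC[C@]2(C)C(=C)[Si](C)(C)C | intermediate
11 | (1S,2S,3R)-3-ethynyl-1-methyl-2-[2-(2-methyl-1,3-dioxolan-2-yl)ethyl]-1-[1-(trimethylsilyl)ethenyl]cyclopentane | CC1(OCCO1)CC[C@H]2[C@H](C#C)CC[C@]2(C)C(=C)[Si](C)(C)C | intermediate
12 | methyl 3-{(1R,2S,3S)-3-methyl-2-[2-(2-methyl-1,3-dioxolan-2-yl)ethyl]-3-[1-(trimethylsilyl)ethenyl]cyclopentyl}prop-2-ynoate | CC1(OCCO1)CC[C@H]2[C@H](C#CC(=O)OC)CC[C@]2(C)C(=C)[Si](C)(C)C | intermediate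
13 | methyl (2Z)-3-{(1R,2S,3S)-3-methyl-2-[2-(2-methyl-1,3-dioxolan-2-yl)ethyl]-3-[1-(trimethylsilyl)ethenyl]cyclopentyl}but-2-enoate | CC1(OCCO1)CC[C@H]2[C@H](/C(C)=C\C(=O)OC)CC[C@]2(C)C(=C)[Si](C)(C)C | intermediate
14 | methyl (2Z)-3-{(1R,2S,3S)-3-[1,2-dibromo-1-(trimethylsilyl)ethyl]-3-methyl-2-[2-(2-methyl-1,3-dioxolan-2-yl)ethyl]cyclopentyl}but-2-enoate (dibromide; configuration at the CBr(Si) carbon not defined) | CC1(OCCO1)CC[C@H]2[C@H](/C(C)=C\C(=O)OC)CC[C@]2(C)C(Br)(CBr)[Si](C)(C)C | intermediate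
15 | methyl (2Z)-3-{(1R,2S,3S)-3-(1-bromoethenyl)-3-methyl-2-[2-(2-methyl-1,3-dioxolan-2-yl)ethyl]cyclopentyl}but-2-enoate | CC1(OCCO1)CC[C@H]2[C@H](/C(C)=C\C(=O)OC)CC[C@]2(C)C(Br)=C | intermediate
16 | methyl (2Z)-3-{(1R,2S,3S)-3-(bromoacetyl)-3-methyl-2-[2-(2-methyl-1,3-dioxolan-2-yl)ethyl]cyclopentyl}but-2-enoate | CC1(OCCO1)CC[C@H]2[C@H](/C(C)=C\C(=O)OC)CC[C@]2(C)C(=O)CBr | intermediate
17 | methyl (2Z)-3-[(1R,2S,3S)-3-(bromoacetyl)-3-methyl-2-(3-oxobutyl)cyclopentyl]but-2-enoate | CC(=O)CC[C@H]1[C@H](/C(C)=C\C(=O)OC)CC[C@]1(C)C(=O)CBr | intermediate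
18 | methyl (2Z)-3-[(1S,3R,4R,7S,8R)-3,4-epoxy-1,4-dimethyl-2-oxobicyclo[5.3.0]decan-8-yl]but-2-enoate | O=C1[C@@H]2O[C@]2(C)CC[C@H]2[C@H](/C(C)=C\C(=O)OC)CC[C@]12C | intermediate
19 | methyl (2Z)-3-[(1S,2S,3S,4R,7S,8R)-3,4-epoxy-2-hydroxy-1,4-dimethylbicyclo[5.3.0]decan-8-yl]but-2-enoate | O[C@@H]1[C@@H]2O[C@]2(C)CC[C@H]2[C@H](/C(C)=C\C(=O)OC)CC[C@]12C | intermediate
20 | (2Z)-3-[(1S,2S,3S,4R,7S,8R)-3,4-epoxy-2-hydroxy-1,4-dimethylbicyclo[5.3.0]decan-8-yl]but-2-en-1-ol | O[C@@H]1[C@@H]2O[C@]2(C)CC[C@H]2[C@H](/C(C)=C\CO)CC[C@]12C | intermediate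
21 | (2Z)-3-[(1S,2S,3S,4R,7S,8R)-3,4-epoxy-2-hydroxy-1,4-dimethylbicyclo[5.3.0]decan-8-yl]but-2-enal (Z-enal) | O[C@@H]1[C@@H]2O[C@]2(C)CC[C@H]2[C@H](/C(C)=C\C=O)CC[C@]12C | intermediate
22 | (3E,5Z)-6-[(1S,2S,3S,4R,7S,8R)-3,4-epoxy-2-hydroxy-1,4-dimethylbicyclo[5.3.0]decan-8-yl]hepta-3,5-dien-2-one | O[C@@H]1[C@@H]2O[C@]2(C)CC[C@H]2[C@H](/C(C)=C\C=C\C(C)=O)CC[C@]12C | intermediate
23 | (1S,2S,3S,4R,7S,8R)-3,4-epoxy-8-[(2Z,4E)-6-hydroxy-6-methylhepta-2,4-dien-2-yl]-1,4-dimethylbicyclo[5.3.0]decan-2-ol | O[C@@H]1[C@@H]2O[C@]2(C)CC[C@H]2[C@H](/C(C)=C\C=C\C(C)(C)O)CC[C@]12C | intermediate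
24 | (1S,2S,3S,4R,7S,8R)-3,4-epoxy-8-[(2Z,4E)-6-hydroxy-6-methylhepta-2,4-dien-2-yl]-1,4-dimethylbicyclo[5.3.0]decan-2-yl acetate (CNP0265175.1) | CC(=O)O[C@@H]1[C@@H]2O[C@]2(C)CC[C@H]2[C@H](/C(C)=C\C=C\C(C)(C)O)CC[C@]12C | target

**Totals and risks**

Total step count: 15. Longest linear sequence: 15 steps, from compound 1.

Steps most likely to fail:

1. Step 10 (Proposed new method). Two processes may interfere: C-alkylation of the minor methyl ketone enolate at the bromomethyl carbon (six-membered ring), and oxirane closure on the wrong face, because bromide has to leave syn to the angular methyl. The fallback uses known chemistry, sets out from 17 and returns at 18. Treatment of 17 with SmI2 (THF, −78 °C) should generate the samarium enolate at C3 only and close the ring by an intramolecular Reformatsky-type aldol addition to give the β-hydroxy ketone F1. Mesylation and elimination (MsCl, Et3N, then DBU) should give the conjugated cycloheptenone F2. Nucleophilic epoxidation (H2O2, aq. NaOH, MeOH, 0 °C) should then deliver the hydroperoxide axially to C4 on the face opposite the pseudo-axial C1 methyl and give 18.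

2. Step 11. Facial selectivity of hydride addition may be poor or reversed, because the pseudo-axial C1 methyl shields the face that has to be attacked. The fallback sets out from 18 and returns at 19. Reduction from the open face (for example LiBH(s-Bu)3, THF, −78 °C) would give the C2-epimeric alcohol F3. Mitsunobu inversion (PPh3, DIAD, 4-nitrobenzoic acid, toluene) would give the inverted ester F4, and methanolysis (K2CO3, MeOH) would release 19.

3. Step 3. Discrimination between methyl and silylvinyl on the neighbouring quaternary carbon may be insufficient, or 1,2-addition to the hindered enal may compete. The fallback sets out from the aluminium enolate 4 (generated as in step 1) and returns at 10. The enolate, activated with MeLi, is alkylated at C7 with bromide 7 (HMPA, cat. Bu4NI) and equilibrated with NaOMe, so that the now epimerisable C7 centre settles trans to the silylvinyl group, giving the ketone F5. Reductive cyanation (TosMIC, KOt-Bu, DME/EtOH) gives the nitrile F6, trans at C8 after equilibration, and partial reduction (i-Bu2AlH, toluene, −78 °C, aqueous work-up) gives 10.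

**Further compounds**

F1 | step 10 | methyl (2Z)-3-[(1S,7S,8R)-4-hydroxy-1,4-dimethyl-2-oxobicyclo[5.3.0]decan-8-yl]but-2-enoate (C4 epimers) | O=C1CC(C)(O)CC[C@H]2[C@H](/C(C)=C\C(=O)OC)CC[C@]12C
F2 | step 10 | methyl (2Z)-3-[(1S,7S,8R)-1,4-dimethyl-2-oxobicyclo[5.3.0]dec-3-en-8-yl]but-2-enoate | O=C1C=C(C)CC[C@H]2[C@H](/C(C)=C\C(=O)OC)CC[C@]12C
F3 | step 11 | methyl (2Z)-3-[(1S,2R,3S,4R,7S,8R)-3,4-epoxy-2-hydroxy-1,4-dimethylbicyclo[5.3.0]decan-8-yl]but-2-enoate | O[C@H]1[C@@H]2O[C@]2(C)CC[C@H]2[C@H](/C(C)=C\C(=O)OC)CC[C@]12C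
F4 | step 11 | methyl (2Z)-3-[(1S,2S,3S,4R,7S,8R)-3,4-epoxy-1,4-dimethyl-2-(4-nitrobenzoyloxy)bicyclo[5.3.0]decan-8-yl]but-2-enoate | O=C(O[C@@H]1[C@@H]2O[C@]2(C)CC[C@H]2[C@H](/C(C)=C\C(=O)OC)CC[C@]12C)c1ccc(cc1)[N+](=O)[O-]
F5 | step 3 | (2R,3S)-3-methyl-2-[2-(2-methyl-1,3-dioxolan-2-yl)ethyl]-3-[1-(trimethylsilyl)ethenyl]cyclopentan-1-one | CC1(OCCO1)CC[C@H]2C(=O)CC[C@]2(C)C(=C)[Si](C)(C)C
F6 | step 3 | (1R,2S,3S)-3-methyl-2-[2-(2-methyl-1,3-dioxolan-2-yl)ethyl]-3-[1-(trimethylsilyl)ethenyl]cyclopentane-1-carbonitrile | CC1(OCCO1)CC[C@H]2[C@H](C#N)CC[C@]2(C)C(=C)[Si](C)(C)C
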